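The lactone ring (ring B: C1, O2, C3, C4, C4a, C8a) is cut at C8a–C1 and C4–C3. In one flask, bromine–lithium exchange on the ethyl carbonate of 2-bromo-3-methylphenol triggers a 1,3 O→C shift of the ethoxycarbonyl group (anionic Fries rearrangement). The ester just placed on C8a acidifies the neighbouring methyl (C4), and the lateral carbanion is acylated by a (2E,4E)-dienyl Weinreb amide. The step exploits the contiguous array of benzene ring A: phenol oxygen on C8, then C8a, then C4a bearing C4. C3 enters as a ketone; Corey–Bakshi–Shibata reduction sets (R)-C3 and alkoxide lactonization closes ring B.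

Key step: step 4

Remark: atom labels follow the isochroman-1-one numbering of the target (C1 lactone carbonyl, O2, C3 stereocentre, C4, C4a, C8 bearing OH, C8a). 2-Bromo-3-methylphenol, tetradecanal and triethyl (E)-4-phosphonocrotonate are taken as purchasable.

Step 1
Reactants: 1 2-bromo-3-methylphenol; 2 ethyl chloroformate
Product: 3 ethyl (2-bromo-3-methylphenyl) carbonate
Conditions: K2CO3, acetone, 0 °C → rt
Reagents that add atoms: none
Why: O-acylation of the phenoxide by the chloroformate (carbonate formation by addition–elimination) should be fast and leaves the aryl bromide untouched.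

Step 2
Reactants: 4 tetradecanal; 5 triethyl (E)-4-phosphonocrotonate
Product: 6 ethyl (2E,4E)-octadeca-2,4-dienoate
Conditions: LiOH·H2O, 4 Å molecular sieves, THF, reflux
Reagents that add atoms: none
Why: Vinylogous Horner–Wadsworth–Emmons olefination, in which the γ-deprotonated phosphonate reacts at the carbon next to phosphorus and reversible addition followed by syn-elimination should favour the new (4E) double bond while the (2E) bond of the reagent is kept.

Step 3
Reactants: 6 ethyl (2E,4E)-octadeca-2,4-dienoate
Product: 7 (2E,4E)-N-methoxy-N-methyloctadeca-2,4-dienamide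
Conditions: MeNH(OMe)·HCl + i-PrMgCl (premixed), THF, –20 → 0 °C
Reagents that add atoms: N,O-dimethylhydroxylamine hydrochloride (CNOC.Cl)
Why: Weinreb amide formation by aminolysis of the ester with the chloromagnesium amide of N,O-dimethylhydroxylamine, premixed so that no free Grignard reagent meets the dienoate.

Step 4
Reactants: 3 ethyl (2-bromo-3-methylphenyl) carbonate; 7 (2E,4E)-N-methoxy-N-methyloctadeca-2,4-dienamide
Product: 12 ethyl 2-hydroxy-6-[(3E,5E)-2-oxononadeca-3,5-dien-1-yl]benzoate, via aryllithium 8 (not isolated), via lithium phenoxide ester 9 (not isolated), via benzylic dianion 10 (not isolated), via tetrahedral adduct 11 (not isolated)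
Conditions: t-BuLi (2.05 equiv), THF, –100 → –78 °C; LiN(i-Pr)2 (1.1 equiv), –78 °C; 7 (0.8 equiv), –78 → –40 °C; aq. NH4Cl
Reagents that add atoms: none
Why: t-BuLi exchanges the bromine on the carbon flanked by the carbonate oxygen and the methyl group, and aryllithium 8 attacks its own carbonate carbonyl through a four-membered tetrahedral intermediate that collapses to phenoxide 9, which makes the C8a–C1 bond (halogen–lithium-exchange-triggered anionic ortho-Fries rearrangement). The ester now sits ortho to the methyl group, so LiN(i-Pr)2 removes a benzylic proton to give the o-quinodimethane-type dianion 10 (lateral lithiation of an o-toluate), whose benzylic carbon adds to Weinreb amide 7 to give chelated adduct 11 and, on work-up, ketone 12, which makes the C4–C3 bond. No ring is closed (the only cyclic species is the transient four-membered intermediate of the acyl shift) and no stereocentre is formed, since C3 is carried as a ketone. The step needs regiocontrol of the acyl shift, secured by the bromine that marks C8a as the only lithiated ring carbon. It also needs 1,2- rather than 1,4- or 1,6-addition and mono-acylation, secured by lithium chelation in the stable N-methoxy-N-methyl tetrahedral adduct. Two equivalents of t-BuLi are used so that the tert-butyl bromide formed is destroyed and cannot alkylate the later benzylic anion.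

Step 5
Reactants: 12 ethyl 2-hydroxy-6-[(3E,5E)-2-oxononadeca-3,5-dien-1-yl]benzoate
Product: 13 ethyl 2-hydroxy-6-[(2R,3E,5E)-2-hydroxynonadeca-3,5-dien-1-yl]benzoate
Conditions: (3aS)-1-methyl-3,3-diphenyltetrahydro-1H,3H-pyrrolo[1,2-c][1,3,2]oxazaborole [(S)-Me-CBS, 0.3 equiv], catecholborane (3 equiv), toluene, –78 °C; MeOH, pH 7 buffer
Reagents that add atoms: none
Why: Corey–Bakshi–Shibata reduction, in which the ketone should bind the ring boron of the (S)-oxazaborolidine with the π-bearing dienyl group as the large substituent (as for other trans-enones), so that hydride from the nitrogen-bound catecholborane reaches the face that gives the (2R) alcohol, while catecholborane at –78 °C reduces 1,2 and leaves the diene and the ester alone.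

Step 6
Reactants: 13 ethyl 2-hydroxy-6-[(2R,3E,5E)-2-hydroxynonadeca-3,5-dien-1-yl]benzoate
Product: 15 (3R)-3-[(1E,3E)-heptadeca-1,3-dien-1-yl]-8-hydroxy-3,4-dihydro-1H-isochromen-1-one, via dilithium alkoxide 14 (not isolated)
Conditions: LiN(SiMe3)2 (2.1 equiv), THF, –78 → 0 °C; AcOH
Reagents that add atoms: none
Why: Lactonization by intramolecular transesterification, in which the lithium alkoxide of 14 attacks the neighbouring ethyl ester in a 6-exo-trig closure (the closure known from toluate–aldehyde routes to 3,4-dihydroisocoumarins), and the C3 configuration is kept because the C3–O bond is not broken.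

Compound list
1 | 2-bromo-3-methylphenol | Cc1cccc(O)c1Br | starting material
2 | ethyl chloroformate | CCOC(=O)Cl | starting material
3 | ethyl (2-bromo-3-methylphenyl) carbonate | CCOC(=O)Oc1cccc(C)c1Br | intermediate
4 | tetradecanal | CCCCCCCCCCCCCC=O | starting material
5 | triethyl (E)-4-phosphonocrotonate | CCOC(=O)/C=C/CP(=O)(OCC)OCC | starting material
6 | ethyl (2E,4E)-octadeca-2,4-dienoate | CCCCCCCCCCCCC/C=C/C=C/C(=O)OCC | intermediate
7 | (2E,4E)-N-methoxy-N-methyloctadeca-2,4-dienamide | CCCCCCCCCCCCC/C=C/C=C/C(=O)N(C)OC | intermediate
8 | [2-(ethoxycarbonyloxy)-6-methylphenyl]lithium | CCOC(=O)Oc1cccc(C)c1[Li] | intermediate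
9 | lithium 2-(ethoxycarbonyl)-3-methylphenoxide | CCOC(=O)c1c(C)cccc1O[Li] | intermediate
10 | dilithio dianion of ethyl 2-hydroxy-6-methylbenzoate (phenoxide oxygen and benzylic carbon) | CCOC(=O)c1c(C[Li])cccc1O[Li] | intermediate
11 | dilithium salt of the N-methoxy-N-methyl hemiaminal adduct of 10 and 7 | CCCCCCCCCCCCC/C=C/C=C/C(O[Li])(Cc1cccc(O[Li])c1C(=O)OCC)N(C)OC | intermediate
12 | ethyl 2-hydroxy-6-[(3E,5E)-2-oxononadeca-3,5-dien-1-yl]benzoate | CCCCCCCCCCCCC/C=C/C=C/C(=O)Cc1cccc(O)c1C(=O)OCC | intermediate
13 | ethyl 2-hydroxy-6-[(2R,3E,5E)-2-hydroxynonadeca-3,5-dien-1-yl]benzoate | CCCCCCCCCCCCC/C=C/C=C/[C@H](O)Cc1cccc(O)c1C(=O)OCC | intermediate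
14 | dilithium alkoxide–phenoxide of 13 | CCCCCCCCCCCCC/C=C/C=C/[C@H](O[Li])Cc1cccc(O[Li])c1C(=O)OCC | intermediate
15 | (3R)-3-[(1E,3E)-heptadeca-1,3-dien-1-yl]-8-hydroxy-3,4-dihydro-1H-isochromen-1-one | CCCCCCCCCCCCC/C=C/C=C/[C@H]1Cc2cccc(O)c2C(=O)O1 | target

Total step count: 6. Longest linear sequence: 5 steps (4 → 6 → 7 → 12 → 13 → 15).

Steps most likely to fail

Step 4. The soft benzylic carbanion of 10 may add in a conjugate (1,4 or 1,6) sense to the dienamide or deprotonate its ε-CH2, so that acylation stalls. The fallback sets out from 6 and 3 and comes back at 12. Ester 6 is reduced with i-Bu2AlH (CH2Cl2, –78 °C) to (2E,4E)-octadeca-2,4-dien-1-ol F1, which MnO2 (CH2Cl2) oxidizes to (2E,4E)-octadeca-2,4-dienal F2. Dianion 10 is generated from 3 as in step 4 and F2 is added at –78 °C, where 1,2-addition of a lithium reagent to an aldehyde should outrun the side reactions. Quenching cold with AcOH, before the alkoxide can lactonize, should give racemic ethyl 2-hydroxy-6-[(3E,5E)-2-hydroxynonadeca-3,5-dien-1-yl]benzoate F3. Chemoselective oxidation of the allylic alcohol of F3 with MnO2 should then give 12.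

Step 5. Facial discrimination may be poor because the CH2Ar and dienyl groups are of similar effective size, and conjugate hydride delivery may compete. The fallback sets out from 12 and comes back at 13. Hydride transfer is moved from the oxazaborolidine to an enzyme pocket: an (R)-selective ketoreductase (alcohol dehydrogenase class) chosen from a commercial panel, with NADP+, glucose dehydrogenase and glucose for cofactor recycling, in phosphate buffer pH 7 with DMSO cosolvent at 30 °C. This fallback makes no compound outside the list (F0).

Step 6. Ring closure onto the hindered, phenoxide-deactivated ester may be slow, or base may induce β-elimination that opens the lactone toward a conjugated trienyl benzoate. The fallback sets out from 13 and comes back at 15. The ethyl ester is cleaved with Me3SnOH (1,2-dichloroethane, 70 °C) to 2-hydroxy-6-[(2R,3E,5E)-2-hydroxynonadeca-3,5-dien-1-yl]benzoic acid F4. The ring is then closed by carboxyl activation under neutral conditions (EDC·HCl, DMAP cat., CH2Cl2, 0 °C), which again leaves the C3–O bond intact.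

Further compounds
F1 | step 4 | (2E,4E)-octadeca-2,4-dien-1-ol | CCCCCCCCCCCCC/C=C/C=C/CO
F2 | step 4 | (2E,4E)-octadeca-2,4-dienal | CCCCCCCCCCCCC/C=C/C=C/C=O
F3 | step 4 | racemic ethyl 2-hydroxy-6-[(3E,5E)-2-hydroxynonadeca-3,5-dien-1-yl]benzoate | CCCCCCCCCCCCC/C=C/C=C/C(O)Cc1cccc(O)c1C(=O)OCC
F0 | step 5 | none | none
F4 | step 6 | 2-hydroxy-6-[(2R,3E,5E)-2-hydroxynonadeca-3,5-dien-1-yl]benzoic acid | CCCCCCCCCCCCC/C=C/C=C/[C@H](O)Cc1cccc(O)c1C(=O)O
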